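**Retrosynthetic overview**

1. Ring letters: A = para-phenylene, B = catechol ring, C = 4-alkyl-2-aryloxyphenol ring, D = meta-phenylene. Marchantin H (14) comes from its tri-O-methyl ether 13 by cleavage of the three aryl methyl ethers in the last step.
2. 13 comes from the acyclic tetra-aryl 11: the 18-membered ring is closed at the C(sp2)–C(sp3) bond between C4 of ring A (para to the ring C–O–ring A oxygen) and the neighbouring CH2 of the ring A–CH2CH2–ring B bridge, by one-flask hydroboration of the ring B vinyl group and intramolecular B-alkyl Suzuki–Miyaura coupling with the ring A bromide.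
3. Feature that allows this: the bridge carbons carry no stereocentre and no heteroatom, so the CH2CH2 unit on C1 of ring B is a latent vinyl group whose anti-Markovnikov hydroboration places boron on the very carbon that must bond to ring A. The two diaryl ether oxygens and the ring D–CH2CH2–ring C bridge act as hinges that let the ends of the 18-atom perimeter meet without strain.
4. 11 comes from styrene 4 (rings C and A, bromide) and aryl iodide 8 (rings B and D, vinyl) by the same hydroboration/B-alkyl Suzuki–Miyaura logic at the ring D–CH2 bond, iodide reacting before bromide. 4 comes from isovanillin 1 and boronic acid 2 (Chan–Lam coupling, Wittig methylenation); 8 comes from 3-iodophenol 5 and fluoroaldehyde 6 (SNAr, Wittig methylenation).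
5. Order of ring formation: all four benzene rings are bought; the only ring made is the 18-membered macrocycle (step 6).

Key step: step 6

Remark: compounds 1, 2, 5, 6 and the reagent 9 are taken as catalogue compounds; the methyl ethers already present in 1 and 6 are the only protecting groups (dppf = 1,1'-bis(diphenylphosphino)ferrocene).

**Step 1**
Reactants: 1 isovanillin (3-hydroxy-4-methoxybenzaldehyde); 2 4-bromophenylboronic acid
Product: 3 3-(4-bromophenoxy)-4-methoxybenzaldehyde
Conditions: Cu(OAc)2 (20 mol%), pyridine, 4 Å molecular sieves, CH2Cl2, O2 (1 atm), rt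
Reagents that add atoms: none
Why: Chan–Lam oxidative C–O coupling, in which the aryl group is transferred from boron to divalent copper and joined to the phenoxide oxygen, should give the diaryl ether while the aryl bromide and the aldehyde stay untouched because no zerovalent palladium or strong nucleophile is present.

**Step 2**
Reactants: 3 3-(4-bromophenoxy)-4-methoxybenzaldehyde
Product: 4 2-(4-bromophenoxy)-4-ethenyl-1-methoxybenzene
Conditions: Ph3PCH3Br, KOtBu, THF, 0 °C to rt
Reagents that add atoms: methyltriphenylphosphonium bromide, C[P+](c1ccccc1)(c1ccccc1)c1ccccc1.[Br-]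
Why: Wittig methylenation with the non-stabilised ylide should convert the aromatic aldehyde into the terminal styrene without affecting the aryl bromide or the ethers.

**Step 3**
Reactants: 5 3-iodophenol; 6 2-fluoro-3,4-dimethoxybenzaldehyde
Product: 7 2-(3-iodophenoxy)-3,4-dimethoxybenzaldehyde
Conditions: K2CO3, DMSO, 120 °C
Reagents that add atoms: none
Why: Nucleophilic aromatic substitution (SNAr, addition–elimination): the phenoxide of 5 should attack the fluorine-bearing carbon ortho to the formyl group, which stabilises the Meisenheimer intermediate, while the aryl iodide is inert in the absence of a transition metal.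

**Step 4**
Reactants: 7 2-(3-iodophenoxy)-3,4-dimethoxybenzaldehyde
Product: 8 1-ethenyl-2-(3-iodophenoxy)-3,4-dimethoxybenzene
Conditions: Ph3PCH3Br, KOtBu, THF, 0 °C to rt
Reagents that add atoms: methyltriphenylphosphonium bromide, C[P+](c1ccccc1)(c1ccccc1)c1ccccc1.[Br-]
Why: Wittig methylenation should turn the ring B aldehyde into the vinyl group needed later, the aryl iodide being unreactive towards the ylide at this temperature.

**Step 5**
Reactants: 4 2-(4-bromophenoxy)-4-ethenyl-1-methoxybenzene; 8 1-ethenyl-2-(3-iodophenoxy)-3,4-dimethoxybenzene; 9 9-borabicyclo[3.3.1]nonane (9-BBN)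
Product: 11 2-[3-[2-[3-(4-bromophenoxy)-4-methoxyphenyl]ethyl]phenoxy]-1-ethenyl-3,4-dimethoxybenzene (acyclic tetra-aryl), via alkylborane 10 (not isolated)
Conditions: 4 + 9 (1.0 equiv relative to 4), THF, 0 °C to rt; then aq Cs2CO3, then 8, PdCl2(dppf) (5 mol%), AsPh3 (5 mol%), DMF, rt
Reagents that add atoms: none
Why: One-flask anti-Markovnikov hydroboration/B-alkyl Suzuki–Miyaura coupling: the primary alkylborane 10 should couple at room temperature with the aryl iodide of 8, because zerovalent palladium inserts into C–I far faster than into the electron-rich C–Br bond of ring A, and the vinyl group of 8 is not touched once residual B–H has been destroyed by the aqueous base.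

**Step 6**
Reactants: 11 2-[3-[2-[3-(4-bromophenoxy)-4-methoxyphenyl]ethyl]phenoxy]-1-ethenyl-3,4-dimethoxybenzene; 9 9-borabicyclo[3.3.1]nonane (9-BBN)
Product: 13 marchantin H tri-O-methyl ether (18-membered macrocycle), via alkylborane 12 (not isolated)
Conditions: 11 + 9 (1.5 equiv), THF, rt; then slow addition (syringe pump) into PdCl2(dppf) (15 mol%), AsPh3 (15 mol%), Cs2CO3, THF/DMF/H2O, 65 °C, final concentration about 2 mM
Reagents that add atoms: none
Why: 9-BBN adds to the ring B vinyl group in the anti-Markovnikov sense to give the primary alkylborane 12; after base converts it into the borate, zerovalent palladium (from PdCl2(dppf)) inserts into the C–Br bond of ring A, the primary alkyl group is transferred from boron to divalent palladium and reductive elimination forms the C4(ring A)–CH2 bond. The closest known reaction type is the one-flask hydroboration/B-alkyl Suzuki–Miyaura coupling, which is documented for intramolecular and macrocyclic C(aryl)–CH2 bond formation. The 18-membered ring is closed in an end-to-end macrocyclization mode, the ring-forming event being the reductive elimination from a 19-membered palladacycle that spans both chain ends. No stereocentre is created and the product carries no alkene, so no configurational issue arises. The step needs terminal regioselectivity in the hydroboration, which the bulky 9-BBN and the monosubstituted styrene secure, and oxidative addition at the only remaining carbon–halogen bond, the ring A bromide. It further needs ring closure to outrun oligomerization, protodeboronation and β-hydride elimination, which slow addition of 12 into the catalyst at high dilution, the large bite angle of dppf (fast reductive elimination) and the hinge-like diaryl ether and CH2CH2 units of the substrate are expected to secure.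

**Step 7**
Reactants: 13 marchantin H tri-O-methyl ether
Product: 14 marchantin H
Conditions: BBr3, CH2Cl2, −78 °C to rt; then H2O
Reagents that add atoms: none
Why: Lewis acid-mediated aryl methyl ether cleavage: BBr3 coordinates each methoxy oxygen and bromide removes the methyl group by SN2 attack, whereas the diaryl ether C(sp2)–O bonds cannot be cleaved in this way, so aqueous work-up of the aryl borates should release the three phenols.

**Compound list**

1 | isovanillin (3-hydroxy-4-methoxybenzaldehyde) | COc1ccc(C=O)cc1O | starting material
2 | 4-bromophenylboronic acid | OB(O)c1ccc(Br)cc1 | starting material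
3 | 3-(4-bromophenoxy)-4-methoxybenzaldehyde | COc1ccc(C=O)cc1Oc1ccc(Br)cc1 | intermediate
4 | 2-(4-bromophenoxy)-4-ethenyl-1-methoxybenzene | COc1ccc(C=C)cc1Oc1ccc(Br)cc1 | intermediate
5 | 3-iodophenol | Oc1cccc(I)c1 | starting material
6 | 2-fluoro-3,4-dimethoxybenzaldehyde | COc1ccc(C=O)c(F)c1OC | starting material
7 | 2-(3-iodophenoxy)-3,4-dimethoxybenzaldehyde | COc1ccc(C=O)c(Oc2cccc(I)c2)c1OC | intermediate
8 | 1-ethenyl-2-(3-iodophenoxy)-3,4-dimethoxybenzene | COc1ccc(C=C)c(Oc2cccc(I)c2)c1OC | intermediate
9 | 9-borabicyclo[3.3.1]nonane (9-BBN) | B1C2CCCC1CCC2 | starting material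
10 | 9-[2-[3-(4-bromophenoxy)-4-methoxyphenyl]ethyl]-9-borabicyclo[3.3.1]nonane | COc1ccc(CCB2C3CCCC2CCC3)cc1Oc1ccc(Br)cc1 | intermediate
11 | 2-[3-[2-[3-(4-bromophenoxy)-4-methoxyphenyl]ethyl]phenoxy]-1-ethenyl-3,4-dimethoxybenzene | COc1ccc(CCc2cccc(Oc3c(C=C)ccc(OC)c3OC)c2)cc1Oc1ccc(Br)cc1 | intermediate
12 | 9-[2-[2-[3-[2-[3-(4-bromophenoxy)-4-methoxyphenyl]ethyl]phenoxy]-3,4-dimethoxyphenyl]ethyl]-9-borabicyclo[3.3.1]nonane | COc1ccc(CCc2cccc(Oc3c(CCB4C5CCCC4CCC5)ccc(OC)c3OC)c2)cc1Oc1ccc(Br)cc1 | intermediate
13 | marchantin H tri-O-methyl ether | COc1ccc2cc1Oc1ccc(cc1)CCc1ccc(OC)c(OC)c1Oc1cccc(c1)CC2 | intermediate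
14 | marchantin H | Oc1ccc2cc1Oc1ccc(cc1)CCc1ccc(O)c(O)c1Oc1cccc(c1)CC2 | target

**Step count and risks**

Total step count: 7. Longest linear sequence: 5 steps (1 → 3 → 4 → 11 → 13 → 14, steps 1, 2, 5, 6 and 7; the branch 5/6 → 7 → 8 is equally long).

Steps most likely to fail:

Step 6. Transmetalation of the primary alkyl borate may be slow at high dilution, so that intermolecular coupling to oligomers, protodeboronation of 12, or β-hydride elimination from the alkylpalladium intermediate could outrun ring closure. The fallback sets out from 11 and comes back to the route at 13. It closes the same bond one oxidation level higher, without boron. An intramolecular Heck reaction of the ring A bromide with the ring B vinyl group (Pd(OAc)2, P(o-tol)3, K2CO3, DMF, 110 °C, about 2 mM) should give the macrocyclic (E)-stilbene tri-O-methyl ether F1 by arylpalladium addition to the terminal alkene carbon and syn β-hydride elimination. Hydrogenation of F1 (H2, 1 atm, Pd/C, EtOAc, rt) should then give 13.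

Step 5. The preference for iodide over bromide in the oxidative addition may erode, letting borane 10 couple through its own ring A bromide, or residual 9-BBN may hydroborate the vinyl group of 8 before the coupling. The fallback sets out from 3 and comes back to the route at 11. It builds the ring D–CH2CH2–ring C bridge without palladium and attaches ring B afterwards. Horner–Wadsworth–Emmons olefination of 3 with diethyl (3-hydroxybenzyl)phosphonate (NaH, THF, 0 °C to rt) should give (E)-3-[2-[3-(4-bromophenoxy)-4-methoxyphenyl]ethenyl]phenol F2. Diimide reduction (TsNHNH2, NaOAc, DME/H2O, reflux), which spares the C–Br bond, should give 3-[2-[3-(4-bromophenoxy)-4-methoxyphenyl]ethyl]phenol F3. SNAr of F3 with 6 (K2CO3, DMSO, 120 °C) should give 2-[3-[2-[3-(4-bromophenoxy)-4-methoxyphenyl]ethyl]phenoxy]-3,4-dimethoxybenzaldehyde F4. Wittig methylenation of F4 (Ph3PCH3Br, KOtBu, THF) should give 11.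

Step 1. Protodeboronation and oxidative homocoupling of 2 may consume the boronic acid faster than the weakly nucleophilic, ortho-substituted phenol is arylated, leaving the C–O coupling incomplete. The fallback sets out from 1 and comes back to the route at 3. It replaces the oxidative coupling by an Ullmann-type ether synthesis with an aryl halide: 1 and 1-bromo-4-iodobenzene (CuI, picolinic acid, K3PO4, DMSO, 90 °C) should give 3 directly, the copper catalyst reacting at the C–I bond and leaving the C–Br bond for step 6.

**Further compounds**

F1 | step 6 | macrocyclic (E)-stilbene tri-O-methyl ether (ring A–CH=CH–ring B analogue of 13) | COc1ccc2cc1Oc1ccc(cc1)/C=C/c1ccc(OC)c(OC)c1Oc1cccc(c1)CC2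
F2 | step 5 | (E)-3-[2-[3-(4-bromophenoxy)-4-methoxyphenyl]ethenyl]phenol | COc1ccc(/C=C/c2cccc(O)c2)cc1Oc1ccc(Br)cc1
F3 | step 5 | 3-[2-[3-(4-bromophenoxy)-4-methoxyphenyl]ethyl]phenol | COc1ccc(CCc2cccc(O)c2)cc1Oc1ccc(Br)cc1
F4 | step 5 | 2-[3-[2-[3-(4-bromophenoxy)-4-methoxyphenyl]ethyl]phenoxy]-3,4-dimethoxybenzaldehyde | COc1ccc(CCc2cccc(Oc3c(C=O)ccc(OC)c3OC)c2)cc1Oc1ccc(Br)cc1
F0 | step 1 | none | none
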